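Ring C is formed last. The flavonol comes from oxidative closure (O1–C2 bond, C3–OH) of a 2'-hydroxychalcone, which is the aldol union of a ring A methyl ketone with a ring B benzaldehyde.
Ring B is built first. The strategy rests on its four contiguous substituted carbons C1'–C4', where the neighbours C2' and C3' carry identical prenyl groups. C2'/C3' are the two sp carbons of a symmetrical diprenylacetylene. C1', C6', C5', C4' are C6, C5, C4, C3 of a 3-acyloxy-2-pyrone-6-carboxylate (Diels–Alder reaction, then loss of CO2).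
The C5' oxygen is added afterwards at the only free position ortho to the 4'-phenol (ortho-formylation, Dakin oxidation). The ester then becomes the aldehyde.
Ring A is bought as 2,4,6-trihydroxyacetophenone. Its C8 1,1-dimethylallyl group comes from Claisen rearrangement of the symmetrical 4-O-prenyl ether, and leaving only the flanked 2-OH free forces ring C to close next to that group.
Order of rings: B (cycloaddition), A (purchased), C (oxidative cyclisation).

Key step: step 4

Remark: the target has no stereocentre. The stereocentres of three transient racemic intermediates are erased again, and the only lasting stereochemical element on the way is the E alkene of the chalcone.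

Step 1
Reactants: 1 galactaric acid
Product: 2 potassium 3-acetoxy-2-oxo-2H-pyran-6-carboxylate
Conditions: Ac2O (excess), KOAc (1 equiv), 100 °C
Reagents that add atoms: acetic anhydride CC(=O)OC(C)=O; potassium acetate CC(=O)[O-].[K+]
Why: This is the known dehydrative cyclisation of an aldaric acid, in which peracetylation, closure of the C5 oxygen onto C1 as a six-membered lactone and two acetate-promoted E1cB losses of acetic acid give the conjugated 2-pyrone, erasing all four stereocentres and leaving the C3 enol oxygen already masked as its acetate.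

Step 2
Reactants: 2 potassium 3-acetoxy-2-oxo-2H-pyran-6-carboxylate
Product: 3 methyl 3-acetoxy-2-oxo-2H-pyran-6-carboxylate
Conditions: MeI, DMF, rt
Reagents that add atoms: iodomethane CI
Why: SN2 O-alkylation of a carboxylate salt in a dipolar aprotic solvent needs neither acid nor alkoxide, so the enol acetate and the ring-opening-prone pyrone lactone are left alone.

Step 3
Reactants: 4 ethynylmagnesium bromide; 5 1-bromo-3-methylbut-2-ene (prenyl bromide, 2 equiv in two portions)
Product: 8 2,9-dimethyldeca-2,8-dien-5-yne, via 5-methylhex-4-en-1-yne 6 (not isolated), via alkynylmagnesium bromide 7 (not isolated)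
Conditions: CuCl (cat.), 5, THF, 0 → 40 °C; EtMgBr, 40 °C; 5, CuCl (cat.), 50 °C
Reagents that add atoms: none
Why: Copper-catalysed cross-coupling of alkynyl Grignard reagents with an allylic bromide, run once at each end of acetylene, substitutes 5 at its unhindered primary carbon (SN2 rather than SN2') to give the skipped dienyne, and the re-metalation of 6 with EtMgBr is a simple acid–base step.

Step 4
Reactants: 3 methyl 3-acetoxy-2-oxo-2H-pyran-6-carboxylate; 8 2,9-dimethyldeca-2,8-dien-5-yne
Product: 10 methyl 4-acetoxy-2,3-bis(3-methylbut-2-enyl)benzoate, via bicyclic lactone adduct 9 (not isolated)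
Conditions: 8 (3 equiv), BHT (cat.), 1,2-dichlorobenzene, 200 °C, sealed tube
Reagents that add atoms: none
Why: The diene C3=C4–C5=C6 of 3, made electron-poor by the C6 ester and the lactone carbonyl and only weakly enriched by an acetoxy (rather than alkoxy) group, adds the electron-rich dialkylalkyne 8 across C3 and C6 in a concerted inverse-electron-demand [4+2] cycloaddition that forms the C3'–C4' and C1'–C2' bonds and gives the 2-oxabicyclo[2.2.2]octadienone 9. At this temperature 9 expels its O–C(=O) bridge as CO2 in a retro-[4+2] step, so ring B is closed by cycloaddition (both new ring bonds in one event) and becomes aromatic irreversibly. The closest known reaction type is the thermal Diels–Alder/decarboxylation of 2-pyrone carboxylates such as methyl coumalate with unactivated alkynes to give benzoates. No stereocentre remains, because the two bridgehead centres of racemic 9 become sp2 carbons of 10. No regiochemical question arises, since 8 is symmetrical and the pyrone itself places the ester next to C2' and the oxygen next to C3'. The selectivity needed is alkyne over the two trisubstituted alkenes; it rests on the linear and less encumbered alkyne, on the reversibility of alkene adducts that cannot aromatise directly, and on excess 8 with BHT in a base-free medium so that the skipped enyne neither polymerises nor isomerises.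

Step 5
Reactants: 10 methyl 4-acetoxy-2,3-bis(3-methylbut-2-enyl)benzoate
Product: 11 methyl 4-hydroxy-2,3-bis(3-methylbut-2-enyl)benzoate
Conditions: K2CO3 (cat.), MeOH, rt
Reagents that add atoms: none
Why: Base-catalysed transesterification cleaves the activated aryl acetate far faster than the ortho-hindered methyl benzoate, and because no acid is present the freed phenol cannot add to the neighbouring C3 prenyl alkene to form a chroman.

Step 6
Reactants: 11 methyl 4-hydroxy-2,3-bis(3-methylbut-2-enyl)benzoate
Product: 13 methyl 5-formyl-4-hydroxy-2,3-bis(3-methylbut-2-enyl)benzoate, via hydroxymethylphenol 12 (not isolated)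
Conditions: MgCl2, Et3N, (CH2O)n, MeCN, reflux; then dilute HCl
Reagents that add atoms: formaldehyde (as paraformaldehyde) C=O
Why: In this Casnati–Skattebøl ortho-formylation the magnesium phenoxide delivers formaldehyde within a chelate to the only open ortho carbon (C5, the future C5'), a second formaldehyde takes a hydride from the benzylic alkoxide of 12, the method is established for 4-hydroxybenzoates, and it spares the alkenes while avoiding any o-quinone whose carbonyl would sit para to the acidic C2 prenyl CH2.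

Step 7
Reactants: 13 methyl 5-formyl-4-hydroxy-2,3-bis(3-methylbut-2-enyl)benzoate
Product: 15 methyl 4,5-dihydroxy-2,3-bis(3-methylbut-2-enyl)benzoate, via aryl formate 14 (not isolated)
Conditions: 30% H2O2, NaOH, THF/H2O, 0 °C, N2; then HCl
Reagents that add atoms: hydrogen peroxide OO
Why: In the Dakin oxidation hydroperoxide anion adds to the aldehyde, the electron-rich o-phenoxide ring migrates to oxygen to give formate 14, which is saponified in situ, and this nucleophilic oxidant does not epoxidise the unactivated trisubstituted alkenes.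

Step 8
Reactants: 15 methyl 4,5-dihydroxy-2,3-bis(3-methylbut-2-enyl)benzoate
Product: 16 methyl 4,5-bis(methoxymethoxy)-2,3-bis(3-methylbut-2-enyl)benzoate
Conditions: MOMCl, iPr2NEt, CH2Cl2, 0 °C → rt
Reagents that add atoms: chloromethyl methyl ether COCCl
Why: O-alkylation of both catechol oxygens with the reactive α-chloro ether gives acetals that withstand the hydride, hydroxide and alkaline peroxide of the following steps.

Step 9
Reactants: 16 methyl 4,5-bis(methoxymethoxy)-2,3-bis(3-methylbut-2-enyl)benzoate
Product: 17 [4,5-bis(methoxymethoxy)-2,3-bis(3-methylbut-2-enyl)phenyl]methanol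
Conditions: LiAlH4, THF, 0 °C
Reagents that add atoms: none
Why: Hydride reduction of the benzoate to the benzylic alcohol with LiAlH4 leaves isolated alkenes and acetals untouched.

Step 10
Reactants: 17 [4,5-bis(methoxymethoxy)-2,3-bis(3-methylbut-2-enyl)phenyl]methanol
Product: 18 4,5-bis(methoxymethoxy)-2,3-bis(3-methylbut-2-enyl)benzaldehyde
Conditions: MnO2, CH2Cl2, rt
Reagents that add atoms: none
Why: MnO2 oxidises the electron-rich benzylic alcohol selectively and stops at the aldehyde without touching the prenyl groups or the MOM ethers.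

Step 11
Reactants: 19 2,4,6-trihydroxyacetophenone (dried); 20 3-methylbut-2-en-1-ol
Product: 21 1-[2,6-dihydroxy-4-(3-methylbut-2-enyloxy)phenyl]ethanone
Conditions: PPh3, DIAD, THF, 0 °C → rt
Reagents that add atoms: none
Why: The Mitsunobu etherification engages the most acidic and only non-chelated hydroxyl (C4–OH) as pronucleophile and, unlike alkylation of a phloroglucinol-type phenoxide with prenyl bromide, forms no C-prenylated product.

Step 12
Reactants: 21 1-[2,6-dihydroxy-4-(3-methylbut-2-enyloxy)phenyl]ethanone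
Product: 23 1-[2,4,6-trihydroxy-3-(2-methylbut-3-en-2-yl)phenyl]ethanone, via ortho-dienone 22 (not isolated)
Conditions: EtOH/H2O (4:1), 130 °C, sealed tube
Reagents that add atoms: none
Why: In this aromatic Claisen rearrangement the [3,3] shift inverts the allyl unit so that its tertiary carbon bonds to the ring, C3 and C5 of 21 are equivalent by symmetry and the para carbon is blocked by the acetyl group, so tautomerisation of dienone 22 can give one regioisomer only, and a protic medium is known to accelerate this shift for para-acyl aryl prenyl ethers at moderate temperature.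

Step 13
Reactants: 23 1-[2,4,6-trihydroxy-3-(2-methylbut-3-en-2-yl)phenyl]ethanone
Product: 24 1-[2-hydroxy-4,6-bis(methoxymethoxy)-3-(2-methylbut-3-en-2-yl)phenyl]ethanone
Conditions: MOMCl (2.2 equiv), iPr2NEt, CH2Cl2, 0 °C → rt
Reagents that add atoms: chloromethyl methyl ether COCCl
Why: In this selective O-alkylation the non-chelated C4–OH and the unhindered C6–OH react, whereas the C2–OH, wedged between the acetyl group and the quaternary carbon of the 1,1-dimethylallyl group and held in a hydrogen bond to the carbonyl, stays free, which is the pattern known for 3-alkylated phloroacetophenones.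

Step 14
Reactants: 18 4,5-bis(methoxymethoxy)-2,3-bis(3-methylbut-2-enyl)benzaldehyde; 24 1-[2-hydroxy-4,6-bis(methoxymethoxy)-3-(2-methylbut-3-en-2-yl)phenyl]ethanone
Product: 25 (E)-3-[4,5-bis(methoxymethoxy)-2,3-bis(3-methylbut-2-enyl)phenyl]-1-[2-hydroxy-4,6-bis(methoxymethoxy)-3-(2-methylbut-3-en-2-yl)phenyl]prop-2-en-1-one
Conditions: KOH, EtOH/H2O, rt
Reagents that add atoms: none
Why: Claisen–Schmidt condensation of the methyl ketone enolate with the non-enolisable aldehyde followed by E1cB dehydration gives the thermodynamically preferred E enone, and MOM ethers and alkenes are inert to hydroxide.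

Step 15
Reactants: 25 the E chalcone
Product: 27 2-[4,5-bis(methoxymethoxy)-2,3-bis(3-methylbut-2-enyl)phenyl]-3-hydroxy-5,7-bis(methoxymethoxy)-8-(2-methylbut-3-en-2-yl)-4H-chromen-4-one, via trans-dihydroflavonol 26 (not isolated)
Conditions: 30% H2O2, NaOH, MeOH/THF, 0 °C → rt
Reagents that add atoms: hydrogen peroxide OO
Why: In the Algar–Flynn–Oyamada reaction alkaline peroxide oxygenates the enone at Cα while the 2'-phenoxide closes ring C at the benzylic Cβ (six-membered closure, helped by the para C4' alkoxy group that stabilises positive charge at Cβ) to give racemic trans 26, whose two stereocentres are erased on dehydrogenation in the same medium, and because only the 2'-oxygen is free the 1,1-dimethylallyl group must end at C8.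

Step 16
Reactants: 27 the tetra-MOM flavonol
Product: 28 Broussoflavonol C
Conditions: dilute aq. HCl, MeOH, 45 °C
Reagents that add atoms: none
Why: Acid-catalysed acetal exchange with methanol removes all four MOM groups, and dilute acid at mild temperature is the established compromise for prenylated flavonoids that keeps addition of the phenols to the prenyl and 1,1-dimethylallyl alkenes slow.

Compound list
1 | galactaric acid (meso) | OC(=O)[C@H](O)[C@@H](O)[C@@H](O)[C@H](O)C(=O)O | starting material
2 | potassium 3-acetoxy-2-oxo-2H-pyran-6-carboxylate | CC(=O)Oc1ccc(C(=O)[O-])oc1=O.[K+] | intermediate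
3 | methyl 3-acetoxy-2-oxo-2H-pyran-6-carboxylate | CC(=O)Oc1ccc(C(=O)OC)oc1=O | intermediate
4 | ethynylmagnesium bromide | C#C[Mg]Br | starting material
5 | 1-bromo-3-methylbut-2-ene | CC(C)=CCBr | starting material
6 | 5-methylhex-4-en-1-yne | C#CCC=C(C)C | intermediate
7 | (5-methylhex-4-en-1-yn-1-yl)magnesium bromide | CC(C)=CCC#C[Mg]Br | intermediate
8 | 2,9-dimethyldeca-2,8-dien-5-yne | CC(C)=CCC#CCC=C(C)C | intermediate
9 | methyl 4-acetoxy-5,6-bis(3-methylbut-2-enyl)-3-oxo-2-oxabicyclo[2.2.2]octa-5,7-diene-1-carboxylate (racemic, one enantiomer drawn) | COC(=O)[C@@]12OC(=O)[C@@](OC(C)=O)(C=C1)C(CC=C(C)C)=C2CC=C(C)C | intermediate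
10 | methyl 4-acetoxy-2,3-bis(3-methylbut-2-enyl)benzoate | CC(=O)Oc1ccc(C(=O)OC)c(CC=C(C)C)c1CC=C(C)C | intermediate
11 | methyl 4-hydroxy-2,3-bis(3-methylbut-2-enyl)benzoate | COC(=O)c1ccc(O)c(CC=C(C)C)c1CC=C(C)C | intermediate
12 | methyl 4-hydroxy-5-(hydroxymethyl)-2,3-bis(3-methylbut-2-enyl)benzoate | COC(=O)c1cc(CO)c(O)c(CC=C(C)C)c1CC=C(C)C | intermediate
13 | methyl 5-formyl-4-hydroxy-2,3-bis(3-methylbut-2-enyl)benzoate | COC(=O)c1cc(C=O)c(O)c(CC=C(C)C)c1CC=C(C)C | intermediate
14 | methyl 5-(formyloxy)-4-hydroxy-2,3-bis(3-methylbut-2-enyl)benzoate | COC(=O)c1cc(OC=O)c(O)c(CC=C(C)C)c1CC=C(C)C | intermediate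
15 | methyl 4,5-dihydroxy-2,3-bis(3-methylbut-2-enyl)benzoate | COC(=O)c1cc(O)c(O)c(CC=C(C)C)c1CC=C(C)C | intermediate
16 | methyl 4,5-bis(methoxymethoxy)-2,3-bis(3-methylbut-2-enyl)benzoate | COC(=O)c1cc(OCOC)c(OCOC)c(CC=C(C)C)c1CC=C(C)C | intermediate
17 | [4,5-bis(methoxymethoxy)-2,3-bis(3-methylbut-2-enyl)phenyl]methanol | OCc1cc(OCOC)c(OCOC)c(CC=C(C)C)c1CC=C(C)C | intermediate
18 | 4,5-bis(methoxymethoxy)-2,3-bis(3-methylbut-2-enyl)benzaldehyde | O=Cc1cc(OCOC)c(OCOC)c(CC=C(C)C)c1CC=C(C)C | intermediate
19 | 2,4,6-trihydroxyacetophenone | CC(=O)c1c(O)cc(O)cc1O | starting material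
20 | 3-methylbut-2-en-1-ol | CC(C)=CCO | starting material
21 | 1-[2,6-dihydroxy-4-(3-methylbut-2-enyloxy)phenyl]ethanone | CC(=O)c1c(O)cc(OCC=C(C)C)cc1O | intermediate
22 | 4-acetyl-3,5-dihydroxy-6-(2-methylbut-3-en-2-yl)cyclohexa-2,4-dien-1-one (racemic, one enantiomer drawn) | CC(=O)C1=C(O)[C@H](C(C)(C)C=C)C(=O)C=C1O | intermediate
23 | 1-[2,4,6-trihydroxy-3-(2-methylbut-3-en-2-yl)phenyl]ethanone | CC(=O)c1c(O)cc(O)c(C(C)(C)C=C)c1O | intermediate
24 | 1-[2-hydroxy-4,6-bis(methoxymethoxy)-3-(2-methylbut-3-en-2-yl)phenyl]ethanone | CC(=O)c1c(OCOC)cc(OCOC)c(C(C)(C)C=C)c1O | intermediate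
25 | (E)-3-[4,5-bis(methoxymethoxy)-2,3-bis(3-methylbut-2-enyl)phenyl]-1-[2-hydroxy-4,6-bis(methoxymethoxy)-3-(2-methylbut-3-en-2-yl)phenyl]prop-2-en-1-one | C=CC(C)(C)c1c(O)c(C(=O)/C=C/c2cc(OCOC)c(OCOC)c(CC=C(C)C)c2CC=C(C)C)c(OCOC)cc1OCOC | intermediate
26 | trans-2-[4,5-bis(methoxymethoxy)-2,3-bis(3-methylbut-2-enyl)phenyl]-3-hydroxy-5,7-bis(methoxymethoxy)-8-(2-methylbut-3-en-2-yl)chroman-4-one (racemic, 2R,3R enantiomer drawn) | C=CC(C)(C)c1c(OCOC)cc(OCOC)c2C(=O)[C@H](O)[C@@H](c3cc(OCOC)c(OCOC)c(CC=C(C)C)c3CC=C(C)C)Oc12 | intermediate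
27 | 2-[4,5-bis(methoxymethoxy)-2,3-bis(3-methylbut-2-enyl)phenyl]-3-hydroxy-5,7-bis(methoxymethoxy)-8-(2-methylbut-3-en-2-yl)-4H-chromen-4-one | C=CC(C)(C)c1c(OCOC)cc(OCOC)c2c(=O)c(O)c(-c3cc(OCOC)c(OCOC)c(CC=C(C)C)c3CC=C(C)C)oc12 | intermediate
28 | Broussoflavonol C, 2-[4,5-dihydroxy-2,3-bis(3-methylbut-2-enyl)phenyl]-3,5,7-trihydroxy-8-(2-methylbut-3-en-2-yl)-4H-chromen-4-one | C=CC(C)(C)c1c(O)cc(O)c2c(=O)c(O)c(-c3cc(O)c(O)c(CC=C(C)C)c3CC=C(C)C)oc12 | target

Total step count: 16. Longest linear sequence: 12 (steps 1, 2, 4–10, 14–16).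

Steps most likely to fail

Step 4. The cycloaddition of a 3,6-disubstituted pyrone with an internal dialkylalkyne may be too slow at temperatures the pyrone tolerates. The trisubstituted alkenes may also be drawn into competing cycloaddition or ene reactions.
The fallback takes ring B from an existing arene instead of building it. It sets out from prenyl bromide 5 and comes back at aldehyde 18.
- Treatment of 5 with Bu3SnLi (from Bu3SnH and LDA, THF, −78 °C) should give tributyl(3-methylbut-2-enyl)stannane F1.
- Commercial 2,3-dibromo-4,5-dihydroxybenzaldehyde F2 is protected (MOMCl, iPr2NEt, CH2Cl2) as 2,3-dibromo-4,5-bis(methoxymethoxy)benzaldehyde F3.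
- A twofold Stille coupling of F3 with F1 (Pd(PPh3)4, LiCl, DMF, 100 °C) should place both prenyl groups on C2 and C3 and deliver 18 directly.

Step 15. The 6'-alkoxy group may divert ring closure to the α-carbon (five-membered closure leading to aurone formation). The flavonol may also be degraded by prolonged contact with alkaline peroxide.
The fallback separates ring closure from C3 oxygenation. It sets out from ester 16 and ketone 24 and comes back at 27.
- Crossed Claisen condensation of the lithium dianion of 24 with 16 (LiHMDS, THF, −78 °C → reflux) should give 1-[2-hydroxy-4,6-bis(methoxymethoxy)-3-(2-methylbut-3-en-2-yl)phenyl]-3-[4,5-bis(methoxymethoxy)-2,3-bis(3-methylbut-2-enyl)phenyl]propane-1,3-dione F4.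
- Cyclodehydration (PPTS cat., toluene, 80 °C, molecular sieves) closes ring C to the 3-unsubstituted flavone F5.
- LDA at −78 °C lithiates C3 and B(OMe)3 traps the anion as the dimethyl flavon-3-ylboronate F6.
- H2O2/AcOH in the same flask oxidises the C–B bond to the 3-hydroxyl of 27.

Step 12. The prenyl ether may ionise in the hot protic medium (loss or 1,3-shift of the prenyl group). The new o-(1,1-dimethylallyl)phenol may undergo abnormal Claisen rearrangement or close to a dihydrobenzofuran.
The fallback moves the sigmatropic step to the flavonol stage, where 7-prenyloxyflavones are known to give 8-(1,1-dimethylallyl)flavones. It also removes the need for step 13. It sets out from 21 and comes back at 28.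
- Mono-protection of 21 (MOMCl, 1 equiv, iPr2NEt) gives 1-[2-hydroxy-6-(methoxymethoxy)-4-(3-methylbut-2-enyloxy)phenyl]ethanone F7.
- Claisen–Schmidt condensation with 18 (KOH, EtOH) gives the 4'-prenyloxychalcone F8.
- Alkaline H2O2 gives the 7-prenyloxyflavonol F9.
- Heating in N,N-diethylaniline at 190 °C should move the allyl unit to C8, since C6 is flanked by the 5-OMOM group, giving the 7-hydroxy-8-(1,1-dimethylallyl)flavonol F10.
- Dilute HCl in MeOH then removes the three MOM groups to give 28.

Further compounds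
F1 | step 4 | tributyl(3-methylbut-2-enyl)stannane | CCCC[Sn](CCCC)(CCCC)CC=C(C)C
F2 | step 4 | 2,3-dibromo-4,5-dihydroxybenzaldehyde | O=Cc1cc(O)c(O)c(Br)c1Br
F3 | step 4 | 2,3-dibromo-4,5-bis(methoxymethoxy)benzaldehyde | O=Cc1cc(OCOC)c(OCOC)c(Br)c1Br
F4 | step 15 | 1-[2-hydroxy-4,6-bis(methoxymethoxy)-3-(2-methylbut-3-en-2-yl)phenyl]-3-[4,5-bis(methoxymethoxy)-2,3-bis(3-methylbut-2-enyl)phenyl]propane-1,3-dione | C=CC(C)(C)c1c(O)c(C(=O)CC(=O)c2cc(OCOC)c(OCOC)c(CC=C(C)C)c2CC=C(C)C)c(OCOC)cc1OCOC
F5 | step 15 | 2-[4,5-bis(methoxymethoxy)-2,3-bis(3-methylbut-2-enyl)phenyl]-5,7-bis(methoxymethoxy)-8-(2-methylbut-3-en-2-yl)-4H-chromen-4-one | C=CC(C)(C)c1c(OCOC)cc(OCOC)c2c(=O)cc(-c3cc(OCOC)c(OCOC)c(CC=C(C)C)c3CC=C(C)C)oc12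
F6 | step 15 | dimethyl {2-[4,5-bis(methoxymethoxy)-2,3-bis(3-methylbut-2-enyl)phenyl]-5,7-bis(methoxymethoxy)-8-(2-methylbut-3-en-2-yl)-4-oxo-4H-chromen-3-yl}boronate | C=CC(C)(C)c1c(OCOC)cc(OCOC)c2c(=O)c(B(OC)OC)c(-c3cc(OCOC)c(OCOC)c(CC=C(C)C)c3CC=C(C)C)oc12
F7 | step 12 | 1-[2-hydroxy-6-(methoxymethoxy)-4-(3-methylbut-2-enyloxy)phenyl]ethanone | CC(=O)c1c(O)cc(OCC=C(C)C)cc1OCOC
F8 | step 12 | (E)-3-[4,5-bis(methoxymethoxy)-2,3-bis(3-methylbut-2-enyl)phenyl]-1-[2-hydroxy-6-(methoxymethoxy)-4-(3-methylbut-2-enyloxy)phenyl]prop-2-en-1-one | CC(C)=CCOc1cc(O)c(C(=O)/C=C/c2cc(OCOC)c(OCOC)c(CC=C(C)C)c2CC=C(C)C)c(OCOC)c1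
F9 | step 12 | 2-[4,5-bis(methoxymethoxy)-2,3-bis(3-methylbut-2-enyl)phenyl]-3-hydroxy-5-(methoxymethoxy)-7-(3-methylbut-2-enyloxy)-4H-chromen-4-one | CC(C)=CCOc1cc(OCOC)c2c(=O)c(O)c(-c3cc(OCOC)c(OCOC)c(CC=C(C)C)c3CC=C(C)C)oc2c1
F10 | step 12 | 2-[4,5-bis(methoxymethoxy)-2,3-bis(3-methylbut-2-enyl)phenyl]-3,7-dihydroxy-5-(methoxymethoxy)-8-(2-methylbut-3-en-2-yl)-4H-chromen-4-one | C=CC(C)(C)c1c(O)cc(OCOC)c2c(=O)c(O)c(-c3cc(OCOC)c(OCOC)c(CC=C(C)C)c3CC=C(C)C)oc12
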